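**Retrosynthetic overview**
- Target enone ⇐ its 4,5-dihydro acyloin; the C4=C5 double bond is introduced last by selenoxide dehydrogenation.
- Key disconnection C1–C6: a ring-closing NHC crossed benzoin. The C6 aldehyde reacts as an acyl anion (Breslow intermediate) with the C1 ketone that already carries both benzoates, closing the only carbocycle and creating the quaternary carbinol.
- The keto aldehyde is stored as a γ-lactol through O-3 ⇐ dibenzoate of a methyl furanoside ⇐ alkene triol (ozonolysis, glycosidation).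
- C2–C3 bond and both of its stereocentres ⇐ amine-catalysed syn-aldol of dihydroxyacetone with pent-4-enal (the terminal alkene is the latent C6 aldehyde).
- Ring order: temporary oxolane (protecting ring, step 2) → opened again → cyclohexanone (step 5).

Assumption: target atoms are labelled C1 (C(OH)CH2OBz), C2 (CHOBz), C3 (CHOH), C4=C5, C6 (C=O), C7 (CH2OBz); the given SMILES is then (1R,2S,3R). 1,3-Dihydroxyacetone is used as its commercial dimer.

**Step 1**
Reactants: 1 1,3-dihydroxyacetone; 2 pent-4-enal
Product: 3 (3S,4R)-1,3,4-trihydroxyoct-7-en-2-one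
Conditions: O-tert-butyl-D-threonine (20 mol %), 5-methyl-1H-tetrazole (10 mol %), N-methylpyrrolidone/H2O 97:3, 1 in excess (3 equiv), rt
Reagents that add atoms: none
Why: Primary-amine (enamine) catalysed direct syn-aldol: the catalyst forms the Z-enamine of dihydroxyacetone (N–H···O hydrogen bond) and its carboxylic acid steers the aldehyde to one face, so target C2 and C3 are set together as the D-threo (3S,4R) pair, the sense expected from the D-configured catalyst by analogy with the proline (3S,4S) anti series.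

**Step 2**
Reactants: 3 (3S,4R)-1,3,4-trihydroxyoct-7-en-2-one
Product: 5 (1S)-1,3-dihydroxy-1-[(2R)-5-methoxyoxolan-2-yl]propan-2-one (anomeric mixture), via hydroxy aldehyde 4 (not isolated)
Conditions: O3, CH2Cl2/MeOH 1:1, −78 °C; Me2S, −78 °C → rt; then TsOH·H2O (5 mol %), MeOH, 0 °C → rt, stopped at the kinetic furanoside
Reagents that add atoms: methanol, CO
Why: Ozonolysis with reductive work-up gives the γ-hydroxy aldehyde, and kinetic Fischer glycosidation closes the five-membered methyl acetal through the C4 hydroxyl (faster than six-ring closure through the ketone-deactivated C3 hydroxyl), masking the aldehyde and O-4 at once and leaving free only the two hydroxyls that must carry benzoates; the acetal carbon is an inconsequential mixture.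

**Step 3**
Reactants: 5 (1S)-1,3-dihydroxy-1-[(2R)-5-methoxyoxolan-2-yl]propan-2-one
Product: 6 (1S)-3-(benzoyloxy)-1-[(2R)-5-methoxyoxolan-2-yl]-2-oxopropyl benzoate
Conditions: BzCl (2.3 equiv), pyridine, 4-(dimethylamino)pyridine (5 mol %), CH2Cl2, 0 °C
Reagents that add atoms: benzoyl chloride, O=C(Cl)c1ccccc1
Why: Simple O-acylation of the primary and the α-keto secondary hydroxyl under mild base at low temperature; no stereocentre is touched.

**Step 4**
Reactants: 6 (1S)-3-(benzoyloxy)-1-[(2R)-5-methoxyoxolan-2-yl]-2-oxopropyl benzoate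
Product: 7 (1S)-3-(benzoyloxy)-1-[(2R)-5-hydroxyoxolan-2-yl]-2-oxopropyl benzoate (lactol, anomeric mixture)
Conditions: AcOH/H2O 4:1, 40 °C
Reagents that add atoms: water, O
Why: Acid-catalysed hydrolysis of the very labile 2-methoxyoxolane acetal; benzoates survive and the lactol keeps O-4 tied up, so no 1,2-benzoyl shift can occur before the ring closure.

**Step 5 (key step)**
Reactants: 7 (1S)-3-(benzoyloxy)-1-[(2R)-5-hydroxyoxolan-2-yl]-2-oxopropyl benzoate
Product: 9 [(1R,2S,3R)-2-(benzoyloxy)-1,3-dihydroxy-6-oxocyclohexyl]methyl benzoate, via open-chain keto aldehyde 8 (not isolated)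
Conditions: 6,7-dihydro-2-(pentafluorophenyl)-5H-pyrrolo[2,1-c][1,2,4]triazol-2-ium tetrafluoroborate (15 mol %), iPr2NEt (15 mol %), CH2Cl2, 4 Å molecular sieves, 25–40 °C
Reagents that add atoms: none
Why: Proposed new method: the lactol opens to the aldehyde, the triazolylidene converts it into the Breslow intermediate (acyl anion equivalent at C6), and this adds intramolecularly to the strongly electrophilic α,α'-bis(benzoyloxy) ketone C1 in a 6-exo closure; C1 is set by a chair transition state in which C2–OBz and C3–OH are trans-diaxial, the free C3 hydroxyl hydrogen-bonds to the ketone oxygen (1,3-syn delivery), C1=O lies anti to C2–OBz and CH2OBz is equatorial, giving C1–OH cis to C3–OH and trans to C2–OBz; the closest known reactions are the NHC-catalysed intramolecular crossed aldehyde–ketone benzoin to six-membered tertiary acyloins and the benzoin cyclisation of sugar-derived dialdehydes to inososes.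

**Step 6**
Reactants: 9 [(1R,2S,3R)-2-(benzoyloxy)-1,3-dihydroxy-6-oxocyclohexyl]methyl benzoate
Product: 11 [(1R,2S,3R)-2-(benzoyloxy)-1,3-dihydroxy-6-oxocyclohex-4-en-1-yl]methyl benzoate (target), via phenylselanyl ketone 10 (not isolated)
Conditions: PhSeCl (1.2 equiv), EtOAc, rt; then 30% H2O2, pyridine, CH2Cl2, 0 °C → rt
Reagents that add atoms: none
Why: Acid-mediated α-selenenylation at C5, the only enolisable position (C1 is quaternary), followed by selenoxide syn-elimination toward C4 (Reich–Sharpless dehydrogenation) gives the enone without touching C1–C3.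

**Compound list**
1 | 1,3-dihydroxyacetone (sold as the crystalline dimer, monomer in solution) | OCC(=O)CO | starting material
2 | pent-4-enal | C=CCCC=O | starting material
3 | (3S,4R)-1,3,4-trihydroxyoct-7-en-2-one | OCC(=O)[C@@H](O)[C@H](O)CCC=C | intermediate
4 | (4R,5S)-4,5,7-trihydroxy-6-oxoheptanal (open form of the lactol mixture) | OCC(=O)[C@@H](O)[C@H](O)CCC=O | intermediate
5 | (1S)-1,3-dihydroxy-1-[(2R)-5-methoxyoxolan-2-yl]propan-2-one (both anomers) | OCC(=O)[C@@H](O)[C@H]1CCC(OC)O1 | intermediate
6 | (1S)-3-(benzoyloxy)-1-[(2R)-5-methoxyoxolan-2-yl]-2-oxopropyl benzoate (both anomers) | O=C(OCC(=O)[C@@H](OC(=O)c1ccccc1)[C@H]2CCC(OC)O2)c3ccccc3 | intermediate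
7 | (1S)-3-(benzoyloxy)-1-[(2R)-5-hydroxyoxolan-2-yl]-2-oxopropyl benzoate (both anomers) | O=C(OCC(=O)[C@@H](OC(=O)c1ccccc1)[C@H]2CCC(O)O2)c3ccccc3 | intermediate
8 | (3S,4R)-1-(benzoyloxy)-4-hydroxy-2,7-dioxoheptan-3-yl benzoate | O=C(OCC(=O)[C@@H](OC(=O)c1ccccc1)[C@H](O)CCC=O)c2ccccc2 | intermediate
9 | [(1R,2S,3R)-2-(benzoyloxy)-1,3-dihydroxy-6-oxocyclohexyl]methyl benzoate | O=C(OC[C@]1(O)C(=O)CC[C@@H](O)[C@@H]1OC(=O)c2ccccc2)c3ccccc3 | intermediate
10 | [(1R,2S,3R)-2-(benzoyloxy)-1,3-dihydroxy-6-oxo-5-(phenylselanyl)cyclohexyl]methyl benzoate (C5 epimers) | O=C(OC[C@]1(O)C(=O)C([Se]c2ccccc2)C[C@@H](O)[C@@H]1OC(=O)c3ccccc3)c4ccccc4 | intermediate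
11 | [(1R,2S,3R)-2-(benzoyloxy)-1,3-dihydroxy-6-oxocyclohex-4-en-1-yl]methyl benzoate | O=C(OC[C@]1(O)C(=O)C=C[C@@H](O)[C@@H]1OC(=O)c2ccccc2)c3ccccc3 | target

**Total step count:** 6. **Longest linear sequence:** 6 steps (1 → 11).

**Steps most likely to fail, with fallbacks**

Most at risk is step 5. An all-equatorial, Felkin-type chair would give the C1 epimer, and on simple Felkin and steric grounds that epimer could well be the major product. The base can also cause a benzoyl shift, C2 epimerisation, β-elimination of the lactol oxygen, or a competing five-ring aldol. The fallback sets out from 5 and comes back at 9. Instead of benzoylating O-7 and O-2, it ties them together so that the acceptor ketone sits in a six-membered ring. The tethered acyl anion can then only close a cis-fused bicycle (C1–OH cis to C2–H, the required configuration), and no base-labile ester is present during the ring closure.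
- tBu2Si(OTf)2 and 2,6-lutidine convert 5 into the silylene ketone (4S)-2,2-di-tert-butyl-4-[(2R)-5-methoxyoxolan-2-yl]-1,3,2-dioxasilinan-5-one F3.
- Aqueous AcOH hydrolyses the methyl acetal to the lactol F4.
- The same triazolium salt with iPr2NEt closes the cis-fused silylene acyloin F5.
- 2,2-Dimethoxypropane with camphor-10-sulfonic acid bridges the cis-1,3-diol (C1–OH and C3–OH) as the acetonide F6.
- HF·pyridine removes the silylene to give the diol acetonide F7.
- BzCl in pyridine gives the dibenzoate acetonide F8.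
- Aqueous CF3CO2H removes the acetonide and delivers 9.

Next is step 1. The unbranched aldehyde may self-condense, and the free triol is awkward to isolate. The fallback sets out from 1 and comes back at 3.
- Silylate 1 (tBuMe2SiCl, imidazole, DMF) to 1,3-bis(tert-butyldimethylsilyloxy)propan-2-one F1.
- Run the threonine-catalysed syn-aldol with 2 on this lipophilic donor, which gives the chromatographable (3S,4R)-1,3-bis(tert-butyldimethylsilyloxy)-4-hydroxyoct-7-en-2-one F2.
- Remove both silyl groups with HF in aqueous MeCN to reach 3.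

Third is step 6. Selenenylation next to a quaternary carbon, and the acid and oxidant, may damage the hydroxy benzoate. The fallback sets out from 9 and comes back at 11.
- Me3SiOTf and Et3N in CH2Cl2 (−78 → 0 °C) silylate both hydroxyls and turn the ketone into its trimethylsilyl enol ether, the tris(trimethylsilyl) compound F9.
- Pd(OAc)2 (1.1 equiv) in MeCN dehydrosilylates this (Saegusa–Ito oxidation) to the bis(trimethylsilyl) ether of the target F10.
- Citric acid in MeOH strips the two silyl ethers to give 11.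

**Further compounds**
F1 | step 1 | 1,3-bis(tert-butyldimethylsilyloxy)propan-2-one | CC(C)(C)[Si](C)(C)OCC(=O)CO[Si](C)(C)C(C)(C)C
F2 | step 1 | (3S,4R)-1,3-bis(tert-butyldimethylsilyloxy)-4-hydroxyoct-7-en-2-one | CC(C)(C)[Si](C)(C)OCC(=O)[C@@H](O[Si](C)(C)C(C)(C)C)[C@H](O)CCC=C
F3 | step 5 | (4S)-2,2-di-tert-butyl-4-[(2R)-5-methoxyoxolan-2-yl]-1,3,2-dioxasilinan-5-one | CC(C)(C)[Si]1(OCC(=O)[C@@H](O1)[C@H]2CCC(OC)O2)C(C)(C)C
F4 | step 5 | (4S)-2,2-di-tert-butyl-4-[(2R)-5-hydroxyoxolan-2-yl]-1,3,2-dioxasilinan-5-one | CC(C)(C)[Si]1(OCC(=O)[C@@H](O1)[C@H]2CCC(O)O2)C(C)(C)C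
F5 | step 5 | cis-fused silylene acyloin: (1R,2S,3R)-1,3-dihydroxy-6-oxocyclohexane core of 9 with O-7 and O-2 joined by di-tert-butylsilylene | CC(C)(C)[Si]2(OC[C@]1(O)C(=O)CC[C@@H](O)[C@@H]1O2)C(C)(C)C
F6 | step 5 | F5 with C1–O and C3–O bridged as the isopropylidene acetal | CC(C)(C)[Si]2(OC[C@]1(O3)C(=O)CC[C@@H](OC3(C)C)[C@@H]1O2)C(C)(C)C
F7 | step 5 | (1R,2S,3R)-2-hydroxy-1-(hydroxymethyl)-6-oxocyclohexane-1,3-diol 1,3-O-isopropylidene acetal | OC[C@]1(O3)C(=O)CC[C@@H](OC3(C)C)[C@@H]1O
F8 | step 5 | 1,3-O-isopropylidene acetal of 9 | O=C(OC[C@]1(O3)C(=O)CC[C@@H](OC3(C)C)[C@@H]1OC(=O)c2ccccc2)c4ccccc4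
F9 | step 6 | 1,3-bis-O-trimethylsilyl ether of 9 as its C6 trimethylsilyl enol ether | O=C(OC[C@]1(O[Si](C)(C)C)C(O[Si](C)(C)C)=CC[C@@H](O[Si](C)(C)C)[C@@H]1OC(=O)c2ccccc2)c3ccccc3
F10 | step 6 | 1,3-bis-O-trimethylsilyl ether of 11 | O=C(OC[C@]1(O[Si](C)(C)C)C(=O)C=C[C@@H](O[Si](C)(C)C)[C@@H]1OC(=O)c2ccccc2)c3ccccc3
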